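Amounts of complex with two exchanged were what I wanted from this flask, and they first rise and then fall, as an intermediate's do.

| flask | starting complex | incoming ligand | remark | time |
|---|---|---|---|---|
| Friday's | 10 mM | 20 mM | run made earlier |  |
| Wednesday's | 15 mM | 20 mM | run made earlier |  |
| flask | 20 mM | 20.0 mM |  | 3.0 h |

- Friday's (time / h: complex with two exchanged / %): 0.250: 11.1; 0.500: 22.5; 0.667: 26.6; 1.33: 33.4; 2.00: 32.9; 3.00: 27.5
- Wednesday's (time / h: complex with two exchanged / %): 0.250: 9.2; 0.500: 18.4; 0.667: 22.7; 1.33: 24.7; 2.00: 24.8; 3.00: 20.8

(readings scatter by 0.5 percentage points)



* the moment within 3.0 h at which there is most complex with two exchanged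
* the amount of complex with two exchanged, in percent of the starting complex charged, at that time

I reckoned with rates. The early rate, the amount at 0.500 h over that time, read 4.50 mM h⁻¹ in Friday's run and 5.52 mM h⁻¹ in Wednesday's. The net rate then slowed to zero at peak readings of 3.34 mM and 3.72 mM. Dividing gave 0.742 h and 0.674 h; this peak amount over early rate, the time to the peak at undiminished early rate, I call the fill time.

My zero was the proportional case, where the rate follows the starting complex charged, the fill time stays, and the percent holds. For 1.50 times the charge, the readings instead gave 1.23 times the rate and 0.908 times the fill time. As powers of the charge these are 0.504 and −0.238. Carried to 20 mM at the same incoming ligand, they gave 6.38 mM h⁻¹ and 0.629 h, so I estimated a peak of 4.02 mM, or 20.1 %. Two fill times fell later than 1.33 h and earlier than 2.00 h in both runs, so I expected the peak near 1.26 h.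

The forecast gave 21 % at 1.65 h, later than my time, and said the runs suggested that “the ligand supply limits the yield”. The flask gave 20.0 % at 1.15 h, which is 4.00 mM after 1.83 fill times.

    complex with one exchanged + incoming ligand ⇌ leaving ligand + complex with two exchanged (K = 2.80, k = 3.00 L mol⁻¹ min⁻¹)
    starting complex + incoming ligand ⇌ leaving ligand + complex with one exchanged (K = 1.40, k = 1.60 L mol⁻¹ min⁻¹)
    complex with two exchanged + incoming ligand → over-reaction product (k = 0.530 L mol⁻¹ min⁻¹)

The neighbouring flask, the same but with 8.0 mM of starting complex, took the same reckoning from Friday's run: early rate 4.02 mM h⁻¹, fill time 0.783 h, peak 3.15 mM, or 39.4 % of its charge. That flask gave 37.9 %, and after 3.00 h it held 31.5 % as complex with two exchanged, more than the 22.3 % left as starting complex.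

(All runs were generated by integration with made-up constants; the scatter is artificial.)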